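The numbers in the tables were generated by integration from invented constants, noise included.

To whoever takes the bench from me: alpha and eta are stirring, charged as listed, and these questions are open.

all flasks: substrate 0.20 M
- Thursday's: partner 0.22 M; capture agent 0.020 M; run made earlier
- Monday's: partner 0.26 M; capture agent 0.020 M; run made earlier
- alpha: partner 0.300 M; capture agent 0.0200 M; time 3.0 min
- eta: partner 0.240 M; capture agent 0.0200 M; time 3.0 min

| run | time / s | single product / % | double product / % | substrate / % |
|---|---|---|---|---|
| Thursday's | 10.0 | 14.4 | 1.0 | 80.3 |
| Thursday's | 15.0 | 18.7 | 3.4 | 75.5 |
| Thursday's | 25.0 | 21.8 | 4.9 | 64.8 |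
| Thursday's | 50.0 | 21.2 | 5.1 | 50.0 |
| Thursday's | 90.0 | 23.9 | 8.3 | 42.3 |
| Monday's | 10.0 | 15.8 | 1.7 | 76.7 |
| Monday's | 25.0 | 21.4 | 5.5 | 58.7 |
| Monday's | 40.0 | 22.9 | 5.9 | 50.7 |
| Monday's | 60.0 | 24.0 | 6.4 | 40.9 |
| Monday's | 90.0 | 23.9 | 8.1 | 35.3 |

(standard deviation of a reading: 1 percentage point)

* which of these holds the largest part of the substrate at the end of alpha (double product / substrate / tris adduct / single product)
* which of these holds the largest part of the substrate at the end of eta (double product / substrate / tris adduct / single product)
* final single product in alpha, as a percentage of the substrate charged



I reckon with the partner budget, the partner charged per substrate charged: 1.50 in alpha and 1.20 in eta. I count one partner for each single product, two for each double product and 3 for each tris adduct. I take partner as the limiting reagent and let the products share out its budget. From Monday's last reading I carry over 23.9% single product, my answer for alpha, and 8.1% double product. As a small correction I book the capture agent, 10.0% of the substrate charge, as holding one partner and one substrate each.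

The rest of the budget makes 33.3% tris adduct in alpha and 23.3% in eta. That leaves 24.7% substrate in alpha and 34.7% in eta. So expect more tris adduct than substrate in alpha, and more substrate than tris adduct in eta. Please add no partner, since this sum stands on the charge.

The forecast says tris adduct for alpha, substrate for eta and 24% single product in alpha (20% to 28%), holding that “the partner budget sets the endpoint”. Its substrate in alpha is 27%, against my 24.7%.

    substrate + partner → single product (k = 0.110 L mol⁻¹ s⁻¹)
    partner + single product → double product (k = 0.170 L mol⁻¹ s⁻¹)
    partner + double product → tris adduct (k = 0.550 L mol⁻¹ s⁻¹)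
    single product + capture agent → trapped intermediate (k = 1.50 L mol⁻¹ s⁻¹)

Alpha ends with 33.7% tris adduct, 26.9% substrate and 22.3% single product; eta ends with 35.3% substrate and 23.3% tris adduct. Counting 10.0% trapped intermediate, alpha's products have taken 1.48 of its budget of 1.50, with 1.5% of the partner left. The neighbour flask is alpha with 0.80 M of substrate, so its budget is 0.375 and its capture correction 2.50%. It ends with 0% of its partner, 20.1% single product and 3.61% double product. The budget therefore leaves 2.56% for tris adduct, and the neighbour flask holds 2.56%.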